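**Plan**
- Retrosynthesis: the two C‑acetyl bonds are cut first (ring A by Friedel–Crafts acetylation at one of its two equivalent positions, ring B at C5' by Fries shift of a C4' acetate), then the C6' O‑methyl bond. Ring B is then opened at C5'–C6' and C6'–C1' to carbon monoxide and an acyclic 3‑acetoxy‑1,4‑enyne, which is cut at the ethynyl–C3' bond, at C1'=C2' (olefination) and at the ring A–allyl bond.
- Enabling feature: ring B (the C‑methyl ring; C1' bridge carbon, C2' OH, C3' CH3, C4' OH, C5' acetyl, C6' OCH3) is hexasubstituted with oxygen on C2', C4' and C6', and C6' lies between C1' and C5'. C6' and its oxygen can therefore be CO placed between the two ends of a five‑carbon enyne.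
- Forward: ring A is bought as 5‑methoxyresorcinol. The chain is joined in the order aryl–allyl bond, oxidative cleavage, Horner–Wadsworth–Emmons olefination (C1'=C2' enol ether), ethynylation/acetylation. Ring B then closes in the rhodium‑catalysed carbonylative benzannulation, and O‑methylation, removal of the methoxymethyl (MOM) groups and a Fries/Friedel–Crafts acetylation finish the synthesis.
- Stereochemistry: the target has no stereocentre. Only the Z geometry of the enol ether matters (set in the olefination); the racemic carbinol centre of the enyne disappears on aromatisation.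

Key step: step 8

Remark: ring A is the ring without the C‑methyl group; the chiral compounds 12, 16, 17 and 19 are racemic, which has no consequence for the achiral target.

**Step 1**
Reactants: 1 5‑methoxyresorcinol; 2 chloromethyl methyl ether
Product: 3 1‑methoxy‑3,5‑bis(methoxymethoxy)benzene
Conditions: NaH, MOMCl, DMF, 0 °C → rt
Reagents that add atoms: chloromethyl methyl ether (2), COCCl
Why: Double Williamson O‑alkylation of the bis‑phenoxide is routine for resorcinols, and the MOM ethers later direct the lithiation and can be removed without base or strong acid.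

**Step 2**
Reactants: 3 1‑methoxy‑3,5‑bis(methoxymethoxy)benzene; 4 allyl bromide
Product: 6 5‑methoxy‑1,3‑bis(methoxymethoxy)‑2‑(prop‑2‑en‑1‑yl)benzene, via aryllithium 5 (not isolated)
Conditions: n‑BuLi, THF, 0 °C; then CuBr·SMe2 (10 mol %), allyl bromide, −78 °C → rt
Reagents that add atoms: allyl bromide (4), C=CCBr
Why: Directed ortho‑lithiation should take place at the one position flanked by two OMOM groups (cooperative coordination, stronger than the OMOM/OMe pair), and copper‑catalysed allylation of the aryllithium suppresses halogen–lithium exchange with allyl bromide.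

**Step 3**
Reactants: 6 5‑methoxy‑1,3‑bis(methoxymethoxy)‑2‑(prop‑2‑en‑1‑yl)benzene
Product: 7 2‑[4‑methoxy‑2,6‑bis(methoxymethoxy)phenyl]acetaldehyde
Conditions: OsO4 (2 mol %), NaIO4, 2,6‑lutidine, dioxane/H2O (3:1), rt
Reagents that add atoms: sodium periodate, [Na+].[O-]I(=O)(=O)=O (its oxygen reaches the product through catalytic OsO4, O=[Os](=O)(=O)=O)
Why: Lemieux–Johnson cleavage of the terminal alkene is preferred to ozonolysis because ozone would attack the trioxygenated arene, and 2,6‑lutidine keeps the medium non‑acidic for the MOM ethers.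

**Step 4**
Reactants: 8 diethyl (hydroxymethyl)phosphonate; 2 chloromethyl methyl ether
Product: 9 diethyl [(methoxymethoxy)methyl]phosphonate
Conditions: MOMCl, i‑Pr2NEt, CH2Cl2, 0 °C → rt
Reagents that add atoms: chloromethyl methyl ether (2), COCCl
Why: MOM ether formation on a primary alcohol under amine base is standard and avoids a free alkoxide that could attack phosphorus.

**Step 5**
Reactants: 9 diethyl [(methoxymethoxy)methyl]phosphonate; 10 N‑methoxy‑N‑methylacetamide
Product: 12 diethyl [1‑(methoxymethoxy)‑2‑oxopropyl]phosphonate (racemic), via lithiated phosphonate 11 (not isolated)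
Conditions: LiN(i‑Pr)2, THF, −78 °C; then MeC(O)N(OMe)Me, −78 → 0 °C; aq. NH4Cl
Reagents that add atoms: N‑methoxy‑N‑methylacetamide (10), CON(C)C(C)=O
Why: C‑Acylation of an α‑lithiated phosphonate with a Weinreb amide is the usual entry to β‑ketophosphonates, the chelated adduct preventing over‑addition; the new stereocentre is racemic and is lost in step 6.

**Step 6**
Reactants: 7 2‑[4‑methoxy‑2,6‑bis(methoxymethoxy)phenyl]acetaldehyde; 12 diethyl [1‑(methoxymethoxy)‑2‑oxopropyl]phosphonate
Product: 13 (3Z)‑5‑[4‑methoxy‑2,6‑bis(methoxymethoxy)phenyl]‑3‑(methoxymethoxy)pent‑3‑en‑2‑one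
Conditions: LiCl, DBU, MeCN, 0 °C → rt
Reagents that add atoms: phosphonate 12, CCOP(=O)(OCC)C(OCOC)C(C)=O
Why: Horner–Wadsworth–Emmons olefination under Masamune–Roush conditions is mild enough for an enolisable arylacetaldehyde and should place the acyl group trans to the new CH2Ar substituent (Z enol ether, any E isomer being removed by chromatography), while the twisted 2,6‑disubstituted aryl group offers no driving force for migration of the double bond.

**Step 7**
Reactants: 13 (3Z)‑5‑[4‑methoxy‑2,6‑bis(methoxymethoxy)phenyl]‑3‑(methoxymethoxy)pent‑3‑en‑2‑one; 14 ethynylmagnesium bromide; 15 acetic anhydride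
Product: 17 (4Z)‑6‑[4‑methoxy‑2,6‑bis(methoxymethoxy)phenyl]‑4‑(methoxymethoxy)‑3‑methylhex‑4‑en‑1‑yn‑3‑yl acetate (racemic), via bromomagnesium alkoxide 16 (not isolated)
Conditions: HC≡CMgBr, THF, −78 → 0 °C; then Ac2O, DMAP (cat.), 0 °C → rt
Reagents that add atoms: ethynylmagnesium bromide (14), C#C[Mg]Br; acetic anhydride (15), CC(=O)OC(C)=O
Why: 1,2‑Addition of the alkynyl Grignard reagent to the methyl ketone and acylation of the tertiary magnesium alkoxide in the same flask is a standard route to tertiary propargylic acetates; the carbinol centre forms without control (racemic), which is irrelevant because it becomes aromatic C3'.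

**Step 8**
Reactants: 17 (4Z)‑6‑[4‑methoxy‑2,6‑bis(methoxymethoxy)phenyl]‑4‑(methoxymethoxy)‑3‑methylhex‑4‑en‑1‑yn‑3‑yl acetate; 18 carbon monoxide
Product: 20 5‑hydroxy‑4‑{[4‑methoxy‑2,6‑bis(methoxymethoxy)phenyl]methyl}‑3‑(methoxymethoxy)‑2‑methylphenyl acetate, via cyclohexadienone 19 (not isolated)
Conditions: [RhCl(CO)2]2 (5 mol %), CO (80 atm), CH2Cl2, 80 °C
Reagents that add atoms: carbon monoxide (18), [C-]#[O+]
Why: Monovalent rhodium activates the terminal alkyne, the acetate shifts 1,2 to give a rhodium dienylcarbene, this closes to a rhodacyclohexadiene, CO inserts into a Rh–C bond, and reductive elimination releases dienone 19, which tautomerises to phenol 20. The closest known reaction is the rhodium‑catalysed carbonylative (5+1) benzannulation of 3‑acyloxy‑1,4‑enynes to resorcinol monoesters, applied here to an enyne whose alkene is an enol ether. Ring B closes in a (5+1) mode: the chain C5'–C4'–C3'–C2'–C1' (alkyne CH, acetoxy carbon, carbinol carbon, enol‑ether carbon, alkene terminus) is bridged by the CO carbon C6', the C5'–C6' bond forming by migratory insertion and the C6'–C1' bond by reductive elimination. No lasting stereocentre is created, since the carbinol centre of 17 and C1' of 19 both become aromatic. The step needs 1,2‑ rather than 1,3‑acyloxy migration and CO uptake rather than closure of the carbene onto the alkene to a five‑membered ring; the terminal alkyne favours the 1,2 shift, the CO pressure favours carbonylation, and the Z enol ether keeps the arylmethyl group outside the closing ring. The CO‑derived C6' hydroxyl is then the only free phenol, and the migrated acetate sits on C4' next to the still unsubstituted C5'.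

**Step 9**
Reactants: 20 5‑hydroxy‑4‑{[4‑methoxy‑2,6‑bis(methoxymethoxy)phenyl]methyl}‑3‑(methoxymethoxy)‑2‑methylphenyl acetate; 21 iodomethane
Product: 22 5‑methoxy‑4‑{[4‑methoxy‑2,6‑bis(methoxymethoxy)phenyl]methyl}‑3‑(methoxymethoxy)‑2‑methylphenyl acetate
Conditions: MeI, K2CO3, acetone, rt
Reagents that add atoms: iodomethane (21), CI
Why: Williamson O‑methylation of the only free phenol (C6'–OH) in an aprotic solvent should leave the C4' aryl acetate and the MOM ethers untouched.

**Step 10**
Reactants: 22 5‑methoxy‑4‑{[4‑methoxy‑2,6‑bis(methoxymethoxy)phenyl]methyl}‑3‑(methoxymethoxy)‑2‑methylphenyl acetate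
Product: 23 4‑[(2,6‑dihydroxy‑4‑methoxyphenyl)methyl]‑3‑hydroxy‑5‑methoxy‑2‑methylphenyl acetate
Conditions: ZnBr2, n‑PrSH, CH2Cl2, 0 °C → rt
Reagents that add atoms: none
Why: Lewis‑acid‑assisted MOM cleavage with thiol capture removes the three aryl MOM ethers at or below room temperature, tolerates the aryl acetate, and traps the methoxymethyl cation so that it cannot alkylate the electron‑rich ring A.

**Step 11**
Reactants: 23 4‑[(2,6‑dihydroxy‑4‑methoxyphenyl)methyl]‑3‑hydroxy‑5‑methoxy‑2‑methylphenyl acetate; 15 acetic anhydride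
Product: 24 1‑{5‑[(3‑acetyl‑2,6‑dihydroxy‑4‑methoxyphenyl)methyl]‑2,4‑dihydroxy‑6‑methoxy‑3‑methylphenyl}ethan‑1‑one (target)
Conditions: BF3·OEt2, Ac2O (1.2 equiv), 0 → 50 °C; then aq. NaOAc/MeOH, 50 °C
Reagents that add atoms: acetic anhydride (15), CC(=O)OC(C)=O
Why: Under BF3·OEt2 the C4' acetate should undergo Fries rearrangement to C5', the only free position of ring B, while Ac2O effects Friedel–Crafts C‑acetylation of ring A at one of its two equivalent positions between OH and OMe; one acetyl group deactivates each ring against a second acylation, BF3 does not cleave the methyl ethers, and the methanolic work‑up removes boron and any stray O‑acetate.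

**Compound list**
1 | 5‑methoxyresorcinol (5‑methoxybenzene‑1,3‑diol) | COc1cc(O)cc(O)c1 | starting material
2 | chloromethyl methyl ether | COCCl | starting material
3 | 1‑methoxy‑3,5‑bis(methoxymethoxy)benzene | COCOc1cc(OC)cc(OCOC)c1 | intermediate
4 | allyl bromide | C=CCBr | starting material
5 | [4‑methoxy‑2,6‑bis(methoxymethoxy)phenyl]lithium (not isolated) | [Li]c1c(OCOC)cc(OC)cc1OCOC | intermediate
6 | 5‑methoxy‑1,3‑bis(methoxymethoxy)‑2‑(prop‑2‑en‑1‑yl)benzene | C=CCc1c(OCOC)cc(OC)cc1OCOC | intermediate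
7 | 2‑[4‑methoxy‑2,6‑bis(methoxymethoxy)phenyl]acetaldehyde | O=CCc1c(OCOC)cc(OC)cc1OCOC | intermediate
8 | diethyl (hydroxymethyl)phosphonate | CCOP(=O)(CO)OCC | starting material
9 | diethyl [(methoxymethoxy)methyl]phosphonate | CCOP(=O)(COCOC)OCC | intermediate
10 | N‑methoxy‑N‑methylacetamide | CON(C)C(C)=O | starting material
11 | diethyl [lithio(methoxymethoxy)methyl]phosphonate (not isolated) | CCOP(=O)(OCC)C([Li])OCOC | intermediate
12 | diethyl [1‑(methoxymethoxy)‑2‑oxopropyl]phosphonate (racemic) | CCOP(=O)(OCC)C(OCOC)C(C)=O | intermediate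
13 | (3Z)‑5‑[4‑methoxy‑2,6‑bis(methoxymethoxy)phenyl]‑3‑(methoxymethoxy)pent‑3‑en‑2‑one | CC(=O)/C(OCOC)=C/Cc1c(OCOC)cc(OC)cc1OCOC | intermediate
14 | ethynylmagnesium bromide | C#C[Mg]Br | starting material
15 | acetic anhydride | CC(=O)OC(C)=O | starting material
16 | bromomagnesium (4Z)‑6‑[4‑methoxy‑2,6‑bis(methoxymethoxy)phenyl]‑4‑(methoxymethoxy)‑3‑methylhex‑4‑en‑1‑yn‑3‑olate (racemic, not isolated) | C#CC(C)(O[Mg]Br)/C(OCOC)=C/Cc1c(OCOC)cc(OC)cc1OCOC | intermediate
17 | (4Z)‑6‑[4‑methoxy‑2,6‑bis(methoxymethoxy)phenyl]‑4‑(methoxymethoxy)‑3‑methylhex‑4‑en‑1‑yn‑3‑yl acetate (racemic) | C#CC(C)(OC(C)=O)/C(OCOC)=C/Cc1c(OCOC)cc(OC)cc1OCOC | intermediate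
18 | carbon monoxide | [C-]#[O+] | starting material
19 | 4‑{[4‑methoxy‑2,6‑bis(methoxymethoxy)phenyl]methyl}‑5‑(methoxymethoxy)‑6‑methyl‑3‑oxocyclohexa‑1,5‑dien‑1‑yl acetate (racemic, not isolated) | CC(=O)OC1=CC(=O)C(Cc2c(OCOC)cc(OC)cc2OCOC)C(OCOC)=C1C | intermediate
20 | 5‑hydroxy‑4‑{[4‑methoxy‑2,6‑bis(methoxymethoxy)phenyl]methyl}‑3‑(methoxymethoxy)‑2‑methylphenyl acetate | CC(=O)Oc1cc(O)c(Cc2c(OCOC)cc(OC)cc2OCOC)c(OCOC)c1C | intermediate
21 | iodomethane | CI | starting material
22 | 5‑methoxy‑4‑{[4‑methoxy‑2,6‑bis(methoxymethoxy)phenyl]methyl}‑3‑(methoxymethoxy)‑2‑methylphenyl acetate | CC(=O)Oc1cc(OC)c(Cc2c(OCOC)cc(OC)cc2OCOC)c(OCOC)c1C | intermediate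
23 | 4‑[(2,6‑dihydroxy‑4‑methoxyphenyl)methyl]‑3‑hydroxy‑5‑methoxy‑2‑methylphenyl acetate | CC(=O)Oc1cc(OC)c(Cc2c(O)cc(OC)cc2O)c(O)c1C | intermediate
24 | 1‑{5‑[(3‑acetyl‑2,6‑dihydroxy‑4‑methoxyphenyl)methyl]‑2,4‑dihydroxy‑6‑methoxy‑3‑methylphenyl}ethan‑1‑one | COc1cc(O)c(Cc2c(O)c(C)c(O)c(C(C)=O)c2OC)c(O)c1C(C)=O | target

**Step count**
Total steps: 11. Longest linear sequence: 9 steps (1, 2, 3, 6, 7, 8, 9, 10, 11) from 5‑methoxyresorcinol; steps 4 and 5 form the phosphonate side branch.

**Steps most likely to fail**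

1. Step 8. The acetate may migrate 1,3 instead of 1,2, the carbene may close onto the alkene without taking up CO, or the electron‑rich enol ether may slow metallacycle formation or degrade at 80 °C. Fallback: ring B is brought in as a ready‑made arene and joined to ring A by an aryllithium/aldehyde coupling, setting out from compound 3 and returning at target 24.
   - Lithiation of 3 as in step 2 and quenching with MeI would give 5‑methoxy‑1,3‑bis(methoxymethoxy)‑2‑methylbenzene F1.
   - A second directed lithiation (n‑BuLi, TMEDA, THF) between OMOM and OMe, followed by DMF, would give 6‑methoxy‑2,4‑bis(methoxymethoxy)‑3‑methylbenzaldehyde F2.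
   - Addition of aryllithium 5 (again from 3) to F2 would give [4‑methoxy‑2,6‑bis(methoxymethoxy)phenyl][6‑methoxy‑2,4‑bis(methoxymethoxy)‑3‑methylphenyl]methanol F3.
   - Ionic hydrogenation (Et3SiH, CF3CO2H, CH2Cl2) should remove the benzylic hydroxyl and the four MOM groups to give 4‑[(2,6‑dihydroxy‑4‑methoxyphenyl)methyl]‑5‑methoxy‑2‑methylbenzene‑1,3‑diol F4.
   - Double C‑acetylation of F4 (Ac2O, BF3·OEt2, one acetyl per ring, C5' being the only free site of ring B) would give 24. This last operation shares the acid‑sensitivity risk of step 11.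

2. Step 11. Acid may cleave or scramble the methylene bridge between the two electron‑rich rings, and acylation may run past one acetyl group per ring. Fallback: the acetyl groups are introduced by anionic rather than cationic chemistry on MOM‑protected material, setting out from compound 22 and returning at target 24.
   - Methanolysis of the acetate (K2CO3, MeOH) would give 5‑methoxy‑4‑{[4‑methoxy‑2,6‑bis(methoxymethoxy)phenyl]methyl}‑3‑(methoxymethoxy)‑2‑methylphenol F5.
   - MOM protection (NaH, MOMCl, DMF) would give 1‑methoxy‑2‑{[4‑methoxy‑2,6‑bis(methoxymethoxy)phenyl]methyl}‑3,5‑bis(methoxymethoxy)‑4‑methylbenzene F6.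
   - Directed ortho‑lithiation of each ring between OMOM and OMe (n‑BuLi, TMEDA, THF, one lithium per ring) and quenching with N‑methoxy‑N‑methylacetamide 10 would give 1‑{3‑[(3‑acetyl‑4‑methoxy‑2,6‑bis(methoxymethoxy)phenyl)methyl]‑2‑methoxy‑4,6‑bis(methoxymethoxy)‑5‑methylphenyl}ethan‑1‑one F7.
   - Removal of the four MOM groups with HCl in MeOH, in which formaldehyde is held as its dimethyl acetal, would give 24.

3. Step 6. The arylacetaldehyde may enolise and self‑condense under the basic olefination conditions, and control of the alkene geometry may be incomplete. Fallback: the enone is built by aldol addition and a separate elimination, setting out from aldehyde 7 and returning at enone 13.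
   - Commercial 2‑hydroxy‑N‑methoxy‑N‑methylacetamide would be protected (MOMCl, i‑Pr2NEt) to N‑methoxy‑2‑(methoxymethoxy)‑N‑methylacetamide F8.
   - Addition of the lithium enolate of F8 (LiN(i‑Pr)2, THF, −78 °C), which is faster than proton transfer, to 7 would give 3‑hydroxy‑N‑methoxy‑4‑[4‑methoxy‑2,6‑bis(methoxymethoxy)phenyl]‑2‑(methoxymethoxy)‑N‑methylbutanamide F9 as a diastereomer mixture.
   - Mesylation (MsCl, Et3N) would give the corresponding methanesulfonate, 4‑[4‑methoxy‑2,6‑bis(methoxymethoxy)phenyl]‑1‑[methoxy(methyl)amino]‑2‑(methoxymethoxy)‑1‑oxobutan‑3‑yl methanesulfonate F10.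
   - E1cB elimination with DBU should give the thermodynamically preferred (2Z)‑N‑methoxy‑4‑[4‑methoxy‑2,6‑bis(methoxymethoxy)phenyl]‑2‑(methoxymethoxy)‑N‑methylbut‑2‑enamide F11.
   - Addition of MeMgBr to the Weinreb amide F11 would give 13.

**Further compounds**
F1 | step 8 | 5‑methoxy‑1,3‑bis(methoxymethoxy)‑2‑methylbenzene | Cc1c(OCOC)cc(OC)cc1OCOC
F2 | step 8 | 6‑methoxy‑2,4‑bis(methoxymethoxy)‑3‑methylbenzaldehyde | O=Cc1c(OC)cc(OCOC)c(C)c1OCOC
F3 | step 8 | [4‑methoxy‑2,6‑bis(methoxymethoxy)phenyl][6‑methoxy‑2,4‑bis(methoxymethoxy)‑3‑methylphenyl]methanol (racemic) | OC(c1c(OCOC)cc(OC)cc1OCOC)c1c(OC)cc(OCOC)c(C)c1OCOC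
F4 | step 8 | 4‑[(2,6‑dihydroxy‑4‑methoxyphenyl)methyl]‑5‑methoxy‑2‑methylbenzene‑1,3‑diol | Cc1c(O)cc(OC)c(Cc2c(O)cc(OC)cc2O)c1O
F5 | step 11 | 5‑methoxy‑4‑{[4‑methoxy‑2,6‑bis(methoxymethoxy)phenyl]methyl}‑3‑(methoxymethoxy)‑2‑methylphenol | Cc1c(O)cc(OC)c(Cc2c(OCOC)cc(OC)cc2OCOC)c1OCOC
F6 | step 11 | 1‑methoxy‑2‑{[4‑methoxy‑2,6‑bis(methoxymethoxy)phenyl]methyl}‑3,5‑bis(methoxymethoxy)‑4‑methylbenzene | Cc1c(OCOC)cc(OC)c(Cc2c(OCOC)cc(OC)cc2OCOC)c1OCOC
F7 | step 11 | 1‑{3‑[(3‑acetyl‑4‑methoxy‑2,6‑bis(methoxymethoxy)phenyl)methyl]‑2‑methoxy‑4,6‑bis(methoxymethoxy)‑5‑methylphenyl}ethan‑1‑one | CC(=O)c1c(OC)c(Cc2c(OCOC)cc(OC)c(C(C)=O)c2OCOC)c(OCOC)c(C)c1OCOC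
F8 | step 6 | N‑methoxy‑2‑(methoxymethoxy)‑N‑methylacetamide | COCOCC(=O)N(C)OC
F9 | step 6 | 3‑hydroxy‑N‑methoxy‑4‑[4‑methoxy‑2,6‑bis(methoxymethoxy)phenyl]‑2‑(methoxymethoxy)‑N‑methylbutanamide (diastereomer mixture, racemic) | CON(C)C(=O)C(OCOC)C(O)Cc1c(OCOC)cc(OC)cc1OCOC
F10 | step 6 | 4‑[4‑methoxy‑2,6‑bis(methoxymethoxy)phenyl]‑1‑[methoxy(methyl)amino]‑2‑(methoxymethoxy)‑1‑oxobutan‑3‑yl methanesulfonate (diastereomer mixture, racemic) | CON(C)C(=O)C(OCOC)C(OS(C)(=O)=O)Cc1c(OCOC)cc(OC)cc1OCOC
F11 | step 6 | (2Z)‑N‑methoxy‑4‑[4‑methoxy‑2,6‑bis(methoxymethoxy)phenyl]‑2‑(methoxymethoxy)‑N‑methylbut‑2‑enamide | CON(C)C(=O)/C(OCOC)=C/Cc1c(OCOC)cc(OC)cc1OCOC
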